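**Plan**

- Cuts, in retrosynthetic order: (a) the CH2–C1' bond joining the propane chain to ring B (alkylzinc plus aryl bromide); (b) both CH=CMe2 double bonds of the prenyl groups on C2' and C3' (twofold Wittig olefination of a bis-aldehyde); (c) in ring A the C5–CMe2 bond (aromatic Claisen shift from the C4 oxygen), with the three chain carbons and the C2 oxygen traced to the lactone of umbelliferone.
- Enabling feature: the prenyl groups sit on the neighbouring ring B carbons C2' and C3'. Their ArCH2–CH= carbons are C5–C6 and C8–C7 of a 5,8-dihydronaphthalene, so cleaving the C6=C7 alkene of that ring gives the two aldehyde carbons that the ylide turns into the two prenyl alkenes.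
- Forward, ring B: 5,8-dihydro-1-naphthol is brominated para to OH, formylated ortho, oxidised to the catechol (Dakin), silylated, ozonised and olefinated twice. No ring is formed anywhere in the route; one ring is opened.
- Forward, ring A and union: umbelliferone is O-prenylated, reduced to the phenol/propanol, silylated, rearranged (Claisen) and converted to the propyl iodide; its zinc reagent is coupled with the ring B bromide, and fluoride then frees the four phenols.
- Stereochemistry: the target has no stereocentre, and its alkenes (two isopropylidene, one terminal vinyl) have no geometry, so only regio- and chemoselectivity must be controlled.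

Key step: step 6

Remark on the chemistry: ring A is numbered C1–C6 from the chain-bearing carbon (OH on C2 and C4, 2-methylbut-3-en-2-yl on C5) and ring B C1'–C6' likewise (prenyl on C2' and C3', OH on C4' and C5'); TBS is tert-butyldimethylsilyl; the four starting materials 1, 9, 12 and 13 are assumed to be purchased.

**Ring B fragment**

Step 1
Reactants: 1 5,8-dihydronaphthalen-1-ol
Product: 2 4-bromo-5,8-dihydronaphthalen-1-ol
Conditions: NBS (1.0 equiv), MeCN, −20 → 0 °C, dark
Reagents that add atoms: N-bromosuccinimide, O=C1CCC(=O)N1Br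
Why: Electrophilic aromatic bromination with NBS in a polar solvent attacks the phenol far faster than the isolated cis-alkene and prefers the position para to the hydroxyl (C4), as known for 5,6,7,8-tetrahydro-1-naphthol and 2,3-dialkylphenols, while cold, dark conditions hold back radical bromination and aromatisation of the dihydro ring.

Step 2
Reactants: 2 4-bromo-5,8-dihydronaphthalen-1-ol
Product: 3 4-bromo-1-hydroxy-5,8-dihydronaphthalene-2-carbaldehyde
Conditions: MgCl2, Et3N, (CH2O)n, MeCN, reflux; then 1 M HCl
Reagents that add atoms: formaldehyde (as paraformaldehyde), C=O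
Why: Magnesium-mediated ortho-formylation of phenols (Casnati–Skattebøl reaction) delivers formaldehyde only ortho to the phenoxide oxygen, C2 is the single free ortho position, and a second formaldehyde oxidises the benzylic alkoxide to the aldehyde; bromophenols are standard substrates.

Step 3
Reactants: 3 4-bromo-1-hydroxy-5,8-dihydronaphthalene-2-carbaldehyde
Product: 5 4-bromo-5,8-dihydronaphthalene-1,2-diol, via aryl formate 4 (not isolated)
Conditions: 30% H2O2 (1.2 equiv), NaOH (aq, 1.1 equiv), THF, 0 °C, argon; then 1 M HCl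
Reagents that add atoms: hydrogen peroxide, OO
Why: Dakin oxidation, in which hydroperoxide adds to the ortho-hydroxy aldehyde, aryl migration to oxygen gives formate 4 and hydroxide saponifies it at once, while alkaline H2O2 leaves the unactivated alkene and the aryl bromide untouched.

Step 4
Reactants: 5 4-bromo-5,8-dihydronaphthalene-1,2-diol
Product: 6 4-bromo-1,2-bis(tert-butyldimethylsilyloxy)-5,8-dihydronaphthalene
Conditions: TBSCl (3 equiv), imidazole (6 equiv), DMAP (cat.), DMF, 25 → 50 °C
Reagents that add atoms: tert-butyldimethylsilyl chloride, CC(C)(C)[Si](C)(C)Cl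
Why: Imidazole-promoted silylation caps the air-sensitive catechol directly after its formation and gives aryl silyl ethers that should tolerate ozone, ylide and organozinc chemistry and fall to fluoride at the end.

Step 5
Reactants: 6 4-bromo-1,2-bis(tert-butyldimethylsilyloxy)-5,8-dihydronaphthalene
Product: 8 2,2'-[3-bromo-5,6-bis(tert-butyldimethylsilyloxy)-1,2-phenylene]diacetaldehyde, via ozonide 7 (not isolated)
Conditions: O3, CH2Cl2, −78 °C (Sudan Red 7B end-point); then PPh3, −78 °C → rt; crude 8 used at once
Reagents that add atoms: ozone, [O-][O+]=O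
Why: Ozonolysis of the only alkene (dipolar cycloaddition, Criegee rearrangement to ozonide 7, reduction by PPh3) follows the known cleavage of 1,4-dihydronaphthalenes to 1,2-phenylenediacetaldehydes, and the dye end-point stops the ozone before it reaches the silyloxy arene.

Step 6
Reactants: 8 2,2'-[3-bromo-5,6-bis(tert-butyldimethylsilyloxy)-1,2-phenylene]diacetaldehyde; 9 isopropyltriphenylphosphonium iodide
Product: 11 1-bromo-4,5-bis(tert-butyldimethylsilyloxy)-2,3-bis(3-methylbut-2-en-1-yl)benzene, via isopropylidenetriphenylphosphorane 10 (not isolated)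
Conditions: 9 (4 equiv), KN(SiMe3)2 (3.9 equiv), THF, 0 °C; then crude 8 in THF added at −78 °C, → 0 °C
Reagents that add atoms: none
Why: Twofold Wittig olefination: the unstabilised ylide 10 adds to each aldehyde carbon of 8 to give an oxaphosphetane that collapses by cycloreversion to an ArCH2CH=CMe2 unit and Ph3PO, passing through a mono-olefinated aldehyde. The closest known reaction type is the olefination of arylacetaldehydes with isopropylidenetriphenylphosphorane to make prenylarenes. No ring is closed and no stereocentre is created, and each new trisubstituted alkene carries two identical methyl groups, so no geometry arises. The selectivity needed is carbonyl addition over deprotonation of the acidic ArCH2CHO positions, which would open the way to intramolecular aldol closure to an indene. It should be secured by adding cold, freshly made 8 to an excess of lithium-free ylide, so that each aldehyde always meets ylide in excess and adds before it can enolise and condense. The ortho relationship of the two prenyl groups is guaranteed because both arms come from the C5–C8 bridge of the dihydronaphthalene, the second oxygen having used the only free ortho position and bromine the para position of the starting phenol.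

**Ring A fragment**

Step 7
Reactants: 12 umbelliferone (7-hydroxy-2H-chromen-2-one); 13 prenyl bromide (1-bromo-3-methylbut-2-ene)
Product: 14 7-[(3-methylbut-2-en-1-yl)oxy]-2H-chromen-2-one
Conditions: K2CO3, acetone, reflux
Reagents that add atoms: none
Why: Williamson etherification of the acidic 7-hydroxyl at the primary allylic bromide is the standard way to 7-alkoxycoumarins and leaves the lactone closed.

Step 8
Reactants: 14 7-[(3-methylbut-2-en-1-yl)oxy]-2H-chromen-2-one
Product: 15 7-[(3-methylbut-2-en-1-yl)oxy]chroman-2-one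
Conditions: Cu(OAc)2·H2O (3 mol %), 1,2-bis(diphenylphosphino)benzene (3 mol %), (EtO)2MeSiH (1.5 equiv), t-BuOH (2 equiv), toluene, 0 °C → rt
Reagents that add atoms: none
Why: Copper hydride conjugate reduction, known for coumarins, adds hydride at C4 of the enoate and t-BuOH protonates the copper enolate, while the isolated trisubstituted alkene and the allyl aryl ether are inert; any lactol from over-reduction converges in step 9.

Step 9
Reactants: 15 7-[(3-methylbut-2-en-1-yl)oxy]chroman-2-one
Product: 16 2-(3-hydroxypropyl)-5-[(3-methylbut-2-en-1-yl)oxy]phenol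
Conditions: LiAlH4, THF, 0 °C → rt; H2O, 15% NaOH (aq) work-up
Reagents that add atoms: none
Why: Hydride reduction of the aryl ester lactone opens it to the C2 phenol and the primary alcohol of the three-carbon chain without touching the prenyl ether.

Step 10
Reactants: 16 2-(3-hydroxypropyl)-5-[(3-methylbut-2-en-1-yl)oxy]phenol
Product: 17 tert-butyl{3-[2-(tert-butyldimethylsilyloxy)-4-(3-methylbut-2-en-1-yloxy)phenyl]propoxy}dimethylsilane
Conditions: TBSCl (2.5 equiv), imidazole (5 equiv), DMF, rt
Reagents that add atoms: tert-butyldimethylsilyl chloride, CC(C)(C)[Si](C)(C)Cl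
Why: Standard silylation of both hydroxyls; the bulky silyl ether on the C2 oxygen is also meant to shield C3 in the rearrangement that follows.

Step 11
Reactants: 17 tert-butyl{3-[2-(tert-butyldimethylsilyloxy)-4-(3-methylbut-2-en-1-yloxy)phenyl]propoxy}dimethylsilane
Product: 18 5-(tert-butyldimethylsilyloxy)-4-[3-(tert-butyldimethylsilyloxy)propyl]-2-(2-methylbut-3-en-2-yl)phenol
Conditions: PhNEt2, 190 °C, sealed tube, argon
Reagents that add atoms: none
Why: Aromatic Claisen rearrangement ([3,3] shift with allylic inversion of the prenyl ether to the 1,1-dimethylallyl group, then tautomerisation) should go to the open ortho carbon C5, because C3 lies between the silyloxy group and the ether oxygen where a new quaternary carbon would be severely crowded, and the amine solvent suppresses acid-induced side reactions.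

Step 12
Reactants: 18 5-(tert-butyldimethylsilyloxy)-4-[3-(tert-butyldimethylsilyloxy)propyl]-2-(2-methylbut-3-en-2-yl)phenol
Product: 19 1,5-bis(tert-butyldimethylsilyloxy)-2-[3-(tert-butyldimethylsilyloxy)propyl]-4-(2-methylbut-3-en-2-yl)benzene
Conditions: TBSOTf (1.3 equiv), 2,6-lutidine (2 equiv), CH2Cl2, 0 °C → rt
Reagents that add atoms: tert-butyldimethylsilyl trifluoromethanesulfonate, CC(C)(C)[Si](C)(C)OS(=O)(=O)C(F)(F)F
Why: The silyl triflate with a hindered pyridine base is the standard answer to a phenol flanked by a quaternary carbon, and it removes the acidic proton that an organozinc reagent would not tolerate.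

Step 13
Reactants: 19 1,5-bis(tert-butyldimethylsilyloxy)-2-[3-(tert-butyldimethylsilyloxy)propyl]-4-(2-methylbut-3-en-2-yl)benzene
Product: 20 3-[2,4-bis(tert-butyldimethylsilyloxy)-5-(2-methylbut-3-en-2-yl)phenyl]propan-1-ol
Conditions: camphorsulfonic acid (10 mol %), MeOH/CH2Cl2 (1:1), 0 °C
Reagents that add atoms: none
Why: Acid-catalysed methanolysis cleaves a primary alkyl silyl ether much faster than aryl silyl ethers, an established orthogonality, and the mild acid does not protonate the terminal vinyl group.

Step 14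
Reactants: 20 3-[2,4-bis(tert-butyldimethylsilyloxy)-5-(2-methylbut-3-en-2-yl)phenyl]propan-1-ol
Product: 21 1,5-bis(tert-butyldimethylsilyloxy)-2-(3-iodopropyl)-4-(2-methylbut-3-en-2-yl)benzene
Conditions: PPh3, imidazole, I2 (premixed), CH2Cl2, 0 °C → rt
Reagents that add atoms: iodine, II
Why: Appel-type iodination (Garegg–Samuelsson conditions) activates the primary alcohol as an alkoxyphosphonium ion that iodide displaces by SN2, and premixing PPh3 with I2 keeps free iodine away from the vinyl group.

**Union and deprotection**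

Step 15
Reactants: 21 1,5-bis(tert-butyldimethylsilyloxy)-2-(3-iodopropyl)-4-(2-methylbut-3-en-2-yl)benzene; 11 1-bromo-4,5-bis(tert-butyldimethylsilyloxy)-2,3-bis(3-methylbut-2-en-1-yl)benzene
Product: 23 kazinol C tetrakis(tert-butyldimethylsilyl) ether, via alkylzinc iodide 22 (not isolated)
Conditions: 21 (1.3 equiv), Zn dust (activated by BrCH2CH2Br and Me3SiCl), LiCl, THF, 40 °C; then 11, Pd(OAc)2 (3 mol %), SPhos (6 mol %), THF, 25 → 50 °C
Reagents that add atoms: none
Why: Negishi coupling, in which LiCl-assisted zinc insertion gives 22, zerovalent palladium carrying the bulky biarylphosphine inserts into the hindered electron-rich C–Br bond, and transmetalation and reductive elimination form the CH2–C1' bond under neutral conditions that spare silyl ethers and all three alkenes.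

Step 16
Reactants: 23 kazinol C tetrakis(tert-butyldimethylsilyl) ether
Product: 24 kazinol C
Conditions: Bu4NF (5 equiv), AcOH (5 equiv), THF, 0 °C → rt, argon
Reagents that add atoms: none
Why: Fluoride cleaves all four aryl silyl ethers, and buffering with acetic acid keeps the catechol and the ortho-allylphenols protonated, which should prevent air oxidation and base- or acid-induced cyclisation onto the prenyl groups.

**Compound list**

1 | 5,8-dihydronaphthalen-1-ol (5,8-dihydro-1-naphthol) | Oc1cccc2c1CC=CC2 | starting material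
2 | 4-bromo-5,8-dihydronaphthalen-1-ol | Oc1ccc(Br)c2c1CC=CC2 | intermediate
3 | 4-bromo-1-hydroxy-5,8-dihydronaphthalene-2-carbaldehyde | O=Cc1cc(Br)c2c(c1O)CC=CC2 | intermediate
4 | 4-bromo-1-hydroxy-5,8-dihydronaphthalen-2-yl formate (formed in the flask) | O=COc1cc(Br)c2c(c1O)CC=CC2 | intermediate
5 | 4-bromo-5,8-dihydronaphthalene-1,2-diol | Oc1cc(Br)c2c(c1O)CC=CC2 | intermediate
6 | 4-bromo-1,2-bis(tert-butyldimethylsilyloxy)-5,8-dihydronaphthalene | CC(C)(C)[Si](C)(C)Oc1cc(Br)c2c(c1O[Si](C)(C)C(C)(C)C)CC=CC2 | intermediate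
7 | secondary ozonide of 6, a 1,2,4-trioxolane spanning the former C6 and C7 (formed in the flask) | CC(C)(C)[Si](C)(C)Oc1cc(Br)c2c(c1O[Si](C)(C)C(C)(C)C)CC1OOC(C2)O1 | intermediate
8 | 2,2'-[3-bromo-5,6-bis(tert-butyldimethylsilyloxy)-1,2-phenylene]diacetaldehyde | O=CCc1c(Br)cc(O[Si](C)(C)C(C)(C)C)c(O[Si](C)(C)C(C)(C)C)c1CC=O | intermediate
9 | isopropyltriphenylphosphonium iodide | CC(C)[P+](c1ccccc1)(c1ccccc1)c1ccccc1.[I-] | starting material
10 | isopropylidenetriphenylphosphorane (formed in the flask) | CC(C)=P(c1ccccc1)(c1ccccc1)c1ccccc1 | intermediate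
11 | 1-bromo-4,5-bis(tert-butyldimethylsilyloxy)-2,3-bis(3-methylbut-2-en-1-yl)benzene | Brc1cc(O[Si](C)(C)C(C)(C)C)c(O[Si](C)(C)C(C)(C)C)c(CC=C(C)C)c1CC=C(C)C | intermediate
12 | umbelliferone (7-hydroxy-2H-chromen-2-one) | O=c1ccc2ccc(O)cc2o1 | starting material
13 | prenyl bromide (1-bromo-3-methylbut-2-ene) | CC(C)=CCBr | starting material
14 | 7-[(3-methylbut-2-en-1-yl)oxy]-2H-chromen-2-one | O=c1ccc2ccc(OCC=C(C)C)cc2o1 | intermediate
15 | 7-[(3-methylbut-2-en-1-yl)oxy]chroman-2-one | O=C1CCc2ccc(OCC=C(C)C)cc2O1 | intermediate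
16 | 2-(3-hydroxypropyl)-5-[(3-methylbut-2-en-1-yl)oxy]phenol | OCCCc1ccc(OCC=C(C)C)cc1O | intermediate
17 | tert-butyl{3-[2-(tert-butyldimethylsilyloxy)-4-(3-methylbut-2-en-1-yloxy)phenyl]propoxy}dimethylsilane | CC(C)=CCOc1ccc(CCCO[Si](C)(C)C(C)(C)C)c(O[Si](C)(C)C(C)(C)C)c1 | intermediate
18 | 5-(tert-butyldimethylsilyloxy)-4-[3-(tert-butyldimethylsilyloxy)propyl]-2-(2-methylbut-3-en-2-yl)phenol | C=CC(C)(C)c1cc(CCCO[Si](C)(C)C(C)(C)C)c(O[Si](C)(C)C(C)(C)C)cc1O | intermediate
19 | 1,5-bis(tert-butyldimethylsilyloxy)-2-[3-(tert-butyldimethylsilyloxy)propyl]-4-(2-methylbut-3-en-2-yl)benzene | C=CC(C)(C)c1cc(CCCO[Si](C)(C)C(C)(C)C)c(O[Si](C)(C)C(C)(C)C)cc1O[Si](C)(C)C(C)(C)C | intermediate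
20 | 3-[2,4-bis(tert-butyldimethylsilyloxy)-5-(2-methylbut-3-en-2-yl)phenyl]propan-1-ol | C=CC(C)(C)c1cc(CCCO)c(O[Si](C)(C)C(C)(C)C)cc1O[Si](C)(C)C(C)(C)C | intermediate
21 | 1,5-bis(tert-butyldimethylsilyloxy)-2-(3-iodopropyl)-4-(2-methylbut-3-en-2-yl)benzene | C=CC(C)(C)c1cc(CCCI)c(O[Si](C)(C)C(C)(C)C)cc1O[Si](C)(C)C(C)(C)C | intermediate
22 | {3-[2,4-bis(tert-butyldimethylsilyloxy)-5-(2-methylbut-3-en-2-yl)phenyl]propyl}zinc iodide (formed in the flask) | C=CC(C)(C)c1cc(CCC[Zn]I)c(O[Si](C)(C)C(C)(C)C)cc1O[Si](C)(C)C(C)(C)C | intermediate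
23 | kazinol C tetrakis(tert-butyldimethylsilyl) ether | C=CC(C)(C)c1cc(CCCc2cc(O[Si](C)(C)C(C)(C)C)c(O[Si](C)(C)C(C)(C)C)c(CC=C(C)C)c2CC=C(C)C)c(O[Si](C)(C)C(C)(C)C)cc1O[Si](C)(C)C(C)(C)C | intermediate
24 | kazinol C | C=CC(C)(C)c1cc(CCCc2cc(O)c(O)c(CC=C(C)C)c2CC=C(C)C)c(O)cc1O | target

**Totals**

Total step count: 16. Longest linear sequence: 10 steps (steps 7–16, from umbelliferone 12 to 24); the ring B branch needs 6 steps before the union.

**Steps most likely to fail, with fallbacks**

1. Step 6. The basic ylide may deprotonate the benzylic aldehyde arms faster than it adds, so that enolisation and intramolecular aldol condensation, or decay of the dialdehyde before it meets the ylide, consume the material. The fallback reverses the polarity of the olefination and never isolates an aldehyde. It sets out from 6: the ozonide 7 formed as in step 5 is reduced in the same flask with NaBH4 (CH2Cl2/EtOH, −78 → 0 °C) to 2,2'-[3-bromo-5,6-bis(tert-butyldimethylsilyloxy)-1,2-phenylene]diethanol F1. CBr4/PPh3 in CH2Cl2 converts this to 1-bromo-2,3-bis(2-bromoethyl)-4,5-bis(tert-butyldimethylsilyloxy)benzene F2, and PPh3 in refluxing MeCN gives the bis(triphenylphosphonium) dibromide F3. KN(SiMe3)2 (2.1 equiv) in THF at 0 °C generates the bis-ylide F4, which is quenched with excess acetone (−78 °C → rt). This forms the same two CH=CMe2 bonds and returns to the route at 11.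

2. Step 11. The allyl unit may migrate in part to the wrong ortho carbon (C3, between the two oxygens), and the ortho-(1,1-dimethylallyl)phenol may rearrange further or cyclise onto its own alkene at the temperature needed. The fallback fixes the regiochemistry with a removable blocking atom on the coumarin and traps the phenol as it forms. It sets out from 12: I2/KI in aqueous NH3 gives 7-hydroxy-8-iodo-2H-chromen-2-one F5, and 13 with K2CO3 in acetone gives 8-iodo-7-[(3-methylbut-2-en-1-yl)oxy]-2H-chromen-2-one F6. Heating in PhNEt2 with butyric anhydride forces the shift to C6, giving 7-hydroxy-8-iodo-6-(2-methylbut-3-en-2-yl)-2H-chromen-2-one F7, which is acylated in the flask to 8-iodo-6-(2-methylbut-3-en-2-yl)-2-oxo-2H-chromen-7-yl butanoate F8. Pd(OAc)2/PPh3 with HCO2H/Et3N in DMF at 60 °C removes the iodine to give 6-(2-methylbut-3-en-2-yl)-2-oxo-2H-chromen-7-yl butanoate F9. The copper hydride conditions of step 8 give 6-(2-methylbut-3-en-2-yl)-2-oxochroman-7-yl butanoate F10, and LiAlH4 reduces lactone and ester to 4-(3-hydroxypropyl)-6-(2-methylbut-3-en-2-yl)benzene-1,3-diol F11. TBSOTf (3.5 equiv) with 2,6-lutidine silylates all three hydroxyls and returns to the route at 19.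

3. Step 15. Oxidative addition into the hindered, electron-rich C–Br bond may be slow enough that protonation or β-hydride elimination of the alkylzinc reagent overtakes cross-coupling. The fallback makes ring B the nucleophile and the iodide the electrophile. It sets out from 11: t-BuLi (2 equiv) in THF at −78 °C gives [4,5-bis(tert-butyldimethylsilyloxy)-2,3-bis(3-methylbut-2-en-1-yl)phenyl]lithium F12, and MgBr2·OEt2 converts it to [4,5-bis(tert-butyldimethylsilyloxy)-2,3-bis(3-methylbut-2-en-1-yl)phenyl]magnesium bromide F13. This is alkylated by iodide 21 under Li2CuCl4 catalysis (5 mol %, −20 → 0 °C), returning to the route at 23.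

**Further compounds**

F1 | step 6 | 2,2'-[3-bromo-5,6-bis(tert-butyldimethylsilyloxy)-1,2-phenylene]diethanol | OCCc1c(Br)cc(O[Si](C)(C)C(C)(C)C)c(O[Si](C)(C)C(C)(C)C)c1CCO
F2 | step 6 | 1-bromo-2,3-bis(2-bromoethyl)-4,5-bis(tert-butyldimethylsilyloxy)benzene | BrCCc1c(Br)cc(O[Si](C)(C)C(C)(C)C)c(O[Si](C)(C)C(C)(C)C)c1CCBr
F3 | step 6 | {[3-bromo-5,6-bis(tert-butyldimethylsilyloxy)-1,2-phenylene]di(ethane-2,1-diyl)}bis(triphenylphosphonium) dibromide | Brc1cc(O[Si](C)(C)C(C)(C)C)c(O[Si](C)(C)C(C)(C)C)c(CC[P+](c2ccccc2)(c2ccccc2)c2ccccc2)c1CC[P+](c1ccccc1)(c1ccccc1)c1ccccc1.[Br-].[Br-]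
F4 | step 6 | bis-ylide of F3 (formed in the flask) | Brc1cc(O[Si](C)(C)C(C)(C)C)c(O[Si](C)(C)C(C)(C)C)c(CC=P(c2ccccc2)(c2ccccc2)c2ccccc2)c1CC=P(c1ccccc1)(c1ccccc1)c1ccccc1
F5 | step 11 | 7-hydroxy-8-iodo-2H-chromen-2-one | O=c1ccc2ccc(O)c(I)c2o1
F6 | step 11 | 8-iodo-7-[(3-methylbut-2-en-1-yl)oxy]-2H-chromen-2-one | O=c1ccc2ccc(OCC=C(C)C)c(I)c2o1
F7 | step 11 | 7-hydroxy-8-iodo-6-(2-methylbut-3-en-2-yl)-2H-chromen-2-one (formed in the flask) | C=CC(C)(C)c1cc2ccc(=O)oc2c(I)c1O
F8 | step 11 | 8-iodo-6-(2-methylbut-3-en-2-yl)-2-oxo-2H-chromen-7-yl butanoate | CCCC(=O)Oc1c(I)c2oc(=O)ccc2cc1C(C)(C)C=C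
F9 | step 11 | 6-(2-methylbut-3-en-2-yl)-2-oxo-2H-chromen-7-yl butanoate | CCCC(=O)Oc1cc2oc(=O)ccc2cc1C(C)(C)C=C
F10 | step 11 | 6-(2-methylbut-3-en-2-yl)-2-oxochroman-7-yl butanoate | CCCC(=O)Oc1cc2OC(=O)CCc2cc1C(C)(C)C=C
F11 | step 11 | 4-(3-hydroxypropyl)-6-(2-methylbut-3-en-2-yl)benzene-1,3-diol | C=CC(C)(C)c1cc(CCCO)c(O)cc1O
F12 | step 15 | [4,5-bis(tert-butyldimethylsilyloxy)-2,3-bis(3-methylbut-2-en-1-yl)phenyl]lithium (formed in the flask) | [Li]c1cc(O[Si](C)(C)C(C)(C)C)c(O[Si](C)(C)C(C)(C)C)c(CC=C(C)C)c1CC=C(C)C
F13 | step 15 | [4,5-bis(tert-butyldimethylsilyloxy)-2,3-bis(3-methylbut-2-en-1-yl)phenyl]magnesium bromide (formed in the flask) | Br[Mg]c1cc(O[Si](C)(C)C(C)(C)C)c(O[Si](C)(C)C(C)(C)C)c(CC=C(C)C)c1CC=C(C)C
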